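**Assumptions**
- The target SMILES has no stereocentres. Its only stereo-element is the C5–C1′ biaryl axis, which the SMILES does not encode. I take the (M)-atropisomer as the target; SMILES in the list below are flat.
- The tri-ortho-substituted biaryls 9–11 racemise on the timescale of step 10 (ΔG‡ ≈ 23–26 kcal/mol at 60 °C).
- In step 10 the terminal alkyne inserts with its CH carbon bonded to the arene (isoquinoline C4) and its CH2OBn carbon bonded to N (C3).

**Retrosynthesis**
1. The axis-locked isoquinoline ring is formed last. A chiral-CpRh(III) C–H annulation of a biaryl ketoxime acetate with benzyl propargyl ether closes the pyridine ring and fixes the axis by dynamic kinetic resolution. A final global debenzylation frees both OH groups.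
2. The racemic tri-ortho biaryl comes from a Suzuki coupling of a 2,4-dimethoxy-5-(Bpin)acetophenone with a 4-OBn-5-OMe-2-methylnaphth-1-yl triflate.
3. The naphthalene triflate comes from O-methylplumbagin by reduction, selective C1 triflation and C4 benzylation. The arylboronate comes from 2,4-dimethoxyacetophenone by bromination and borylation.

**Route**

**Step 1**
Reactants: 1 (2′,4′-dimethoxyacetophenone)
Product: 2 (1-(5-bromo-2,4-dimethoxyphenyl)ethan-1-one)
Conditions: NBS, MeCN, 0 °C → rt
Reagents that add atoms: NBS, O=C1CCC(=O)N1Br (adds Br)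
Why: Electrophilic bromination goes to C5, which is para to the 2-OMe and ortho to the 4-OMe and is the most activated unhindered site.

**Step 2**
Reactants: 2
Product: 3 (1-[2,4-dimethoxy-5-(4,4,5,5-tetramethyl-1,3,2-dioxaborolan-2-yl)phenyl]ethan-1-one)
Conditions: B2pin2, PdCl2(dppf), KOAc, dioxane, 90 °C
Reagents that add atoms: B2pin2, CC1(C)OB(OC1(C)C)B1OC(C)(C)C(C)(C)O1 (adds Bpin)
Why: Miyaura borylation; the ketone is tolerated.

**Step 3**
Reactants: 4 (plumbagin, 5-hydroxy-2-methylnaphthalene-1,4-dione)
Product: 5 (5-methoxy-2-methylnaphthalene-1,4-dione)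
Conditions: MeI, Ag2O, CH2Cl2, rt, dark
Reagents that add atoms: MeI, CI (adds CH3)
Why: Ag2O-mediated O-methylation of the chelated peri-phenol.

**Step 4**
Reactants: 5
Product: 6 (5-methoxy-2-methylnaphthalene-1,4-diol)
Conditions: Na2S2O4, THF/H2O (degassed), rt; extract under N2 and use crude
Reagents that add atoms: none
Why: Dithionite reduces the quinone to the hydroquinone.

**Step 5**
Reactants: 6
Product: 7 (4-hydroxy-5-methoxy-2-methylnaphthalen-1-yl trifluoromethanesulfonate)
Conditions: PhNTf2 (1.0 equiv), Et3N (1.1 equiv), CH2Cl2, −20 °C → rt, N2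
Reagents that add atoms: PhNTf2, O=S(=O)(N(c1ccccc1)S(=O)(=O)C(F)(F)F)C(F)(F)F (adds Tf)
Why: The C4–OH is tied up in a peri O–H···OMe chelate, so the free C1–OH reacts selectively (sulfonylation). If the opposite OH reacted, the product would be the wrong regioisomer.

**Step 6**
Reactants: 7
Product: 8 (4-(benzyloxy)-5-methoxy-2-methylnaphthalen-1-yl trifluoromethanesulfonate)
Conditions: BnBr, K2CO3, DMF, 50 °C
Reagents that add atoms: BnBr, BrCc1ccccc1 (adds CH2Ph)
Why: Williamson benzylation of the remaining naphthol; the triflate survives.

**Step 7**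
Reactants: 3 and 8
Product: 9 (1-{5-[4-(benzyloxy)-5-methoxy-2-methylnaphthalen-1-yl]-2,4-dimethoxyphenyl}ethan-1-one, racemic axis)
Conditions: Pd(OAc)2, SPhos, K3PO4 (anhydrous), dioxane, 100 °C
Reagents that add atoms: none
Why: Suzuki–Miyaura coupling; the SPhos ligand copes with the tri-ortho-substituted biaryl bond, which is formed as a rapidly racemising axis.

**Step 8**
Reactants: 9
Product: 10 (the ketoxime of 9)
Conditions: NH2OH·HCl, NaOAc, EtOH, 80 °C
Reagents that add atoms: NH2OH, NO (adds =NOH)
Why: Standard oximation; the benzyl ether, methyl ethers and axis are untouched.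

**Step 9**
Reactants: 10
Product: 11 (the O-acetyl oxime of 9)
Conditions: Ac2O, Et3N, DMAP (cat.), CH2Cl2, rt
Reagents that add atoms: Ac2O, CC(=O)OC(C)=O (adds Ac)
Why: The N–OAc group is both the directing group and the internal oxidant for the next step.

**Step 10**
Reactants: 11 and 12 (benzyl propargyl ether)
Product: 13 ((M)-3-[(benzyloxy)methyl]-5-[4-(benzyloxy)-5-methoxy-2-methylnaphthalen-1-yl]-6,8-dimethoxy-1-methylisoquinoline)
Conditions: 12 (2 equiv), enantiopure [CpˣRhI2]2 (5 mol %), AgSbF6 (20 mol %), CsOAc (30 mol %), TFE, 60 °C, 24 h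
Reagents that add atoms: benzyl propargyl ether 12, C#CCOCc1ccccc1 (adds the C3–C4 unit and CH2OBn)
Why: Proposed new method: the only free ortho C–H of 11 (a6, next to the biaryl axis) is cleaved by a chiral Cp-Rh(III) carboxylate via concerted metalation–deprotonation.
- Curtin–Hammett selection between the rapidly interconverting M and P axial conformers makes this step enantio-determining. The new C–Rh bond then locks the axis.
- Terminal-alkyne insertion places the CH carbon on the aryl and the CH2OBn carbon on Rh. C–N bond formation with N–O cleavage (loss of AcOH) gives the isoquinoline with no external oxidant, converting the labile tri-ortho axis into a stable tetra-ortho axis.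
- Closest known reactions are the Fagnou oxime/alkyne isoquinoline synthesis and chiral-Cp Rh(III) atroposelective C–H functionalisation. Using the annulation itself to set an adjacent biaryl axis by dynamic kinetic resolution is the new element. The ligand enantiomer is chosen to give M.

**Step 11**
Reactants: 13
Product: 14 (Ancistrobenomine A, (M))
Conditions: H2 (1 atm), 10% Pd/C, MeOH/EtOAc, rt
Reagents that add atoms: none
Why: Hydrogenolysis removes both benzyl ethers to give the naphthol OH and the CH2OH; the aryl methyl ethers, the aromatic rings and the now tetra-ortho axis are unaffected.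

**Compound list**

| No. | Name | SMILES | Role |
|---|---|---|---|
| 1 | 2′,4′-dimethoxyacetophenone | COc1ccc(C(C)=O)c(OC)c1 | starting material |
| 2 | 1-(5-bromo-2,4-dimethoxyphenyl)ethanone | CC(=O)c1cc(Br)c(OC)cc1OC | intermediate |
| 3 | 2,4-dimethoxy-5-(Bpin)acetophenone | CC(=O)c1cc(B2OC(C)(C)C(C)(C)O2)c(OC)cc1OC | intermediate |
| 4 | plumbagin | CC1=CC(=O)c2c(O)cccc2C1=O | starting material |
| 5 | 5-methoxy-2-methyl-1,4-naphthoquinone | CC1=CC(=O)c2c(OC)cccc2C1=O | intermediate |
| 6 | 5-methoxy-2-methylnaphthalene-1,4-diol | Cc1cc(O)c2c(OC)cccc2c1O | intermediate |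
| 7 | 4-hydroxy-5-methoxy-2-methylnaphthalen-1-yl triflate | Cc1cc(O)c2c(OC)cccc2c1OS(=O)(=O)C(F)(F)F | intermediate |
| 8 | 4-(benzyloxy)-5-methoxy-2-methylnaphthalen-1-yl triflate | Cc1cc(OCc2ccccc2)c2c(OC)cccc2c1OS(=O)(=O)C(F)(F)F | intermediate |
| 9 | racemic biaryl ketone | CC(=O)c1cc(-c2c(C)cc(OCc3ccccc3)c3c(OC)cccc23)c(OC)cc1OC | intermediate |
| 10 | biaryl ketoxime | CC(=NO)c1cc(-c2c(C)cc(OCc3ccccc3)c3c(OC)cccc23)c(OC)cc1OC | intermediate |
| 11 | biaryl O-acetyl ketoxime | CC(=NOC(C)=O)c1cc(-c2c(C)cc(OCc3ccccc3)c3c(OC)cccc23)c(OC)cc1OC | intermediate |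
| 12 | benzyl propargyl ether | C#CCOCc1ccccc1 | starting material |
| 13 | (M)-dibenzyl-protected Ancistrobenomine A | COc1cc(OC)c2c(C)nc(COCc3ccccc3)cc2c1-c1c(C)cc(OCc2ccccc2)c2c(OC)cccc12 | intermediate |
| 14 | Ancistrobenomine A, (M)-axis | COc1cc(OC)c2c(C)nc(CO)cc2c1-c1c(C)cc(O)c2c(OC)cccc12 | target |

**Total steps:** 11
**Longest linear sequence:** 9 steps (plumbagin → 5 → 6 → 7 → 8 → 9 → 10 → 11 → 13 → 14)

**Three steps most likely to fail**
1. **Step 10 (proposed new method).** Risks are hindered C–H activation next to the axis, terminal-alkyne regiochemistry, and a biaryl axis that is too stable, which would give kinetic resolution instead of dynamic kinetic resolution.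
   Fallback (known chemistry): build the isoquinoline first by a classical Bischler–Napieralski-type route (5-bromo-6,8-dimethoxy-1-methylisoquinoline with a protected 3-CH2OH). Couple it by Suzuki to the naphthylboron partner, then resolve the atropisomers by preparative chiral HPLC. Alternatively, use Bringmann's lactone-bridged biaryl and an atroposelective ring-opening.
2. **Step 5 (C1 vs C4 selectivity in monotriflation).** The regioselectivity rests on chelation and could be wrong or mixed.
   Fallback: build the naphthalene with the oxygen positions fixed by construction. A Staunton–Weinreb lateral-lithiation annulation of methyl 2-methoxy-6-methylbenzoate with tert-butyl crotonate, then aromatisation and decarboxylation, gives 8-methoxy-3-methyl-1-naphthol. NBS then brominates C4, and O-benzylation gives the naphthyl bromide. Couple the bromide with 3 in step 7.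
3. **Step 7 (hindered Suzuki coupling of the naphthyl triflate).** Triflate hydrolysis or protodeboronation of 3 could compete.
   Fallback: reverse the polarity. Convert triflate 8 to the naphthyl-Bpin and couple it with bromide 2 under a different metal system, for example Ni-catalysed Negishi or Kumada coupling from the aryl zinc or magnesium species.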